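**Retrosynthetic overview**
1. The C6–Br bond is made last: target ⇒ 3,5-dibromo-2-(2-bromophenoxy)phenol by OH-directed ortho bromination.
2. C–OH ⇒ C–I: that phenol ⇒ 1,5-dibromo-2-(2-bromophenoxy)-3-iodobenzene (selective I/Mg exchange, borylation, oxidation).
3. Key step: the ortho-iodo diaryl ether ⇒ an aryliodonium phenolate by I→O 1,4-aryl migration. One iodane gives its aryl group to oxygen and leaves its iodine as the placeholder for OH. This replaces an Ullmann, SNAr or Chan–Lam coupling onto a protected bromocatechol.
4. Zwitterion ⇒ 2,4-dibromophenol + (2-bromophenyl)iodine(III) diacetate, which comes from 1-bromo-2-iodobenzene.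
5. No ring is formed. Both benzene rings are bought and only their substituents are changed.

Assumption: the SMILES has no stereocentre and no configurationally stable axis, so the target is achiral and the "single enantiomer" request needs no action.

**Step 1**
Reactants: 1 1-bromo-2-iodobenzene
Product: 2 (2-bromophenyl)-λ3-iodanediyl diacetate
Conditions: mCPBA (1.3 equiv), AcOH, 55 °C, 16 h
Reagents that add atoms: acetic acid, CC(=O)O
Why: This is the standard peracid oxidation of an aryl iodide to the λ3-iodane with ligand exchange in acetic acid, the C–Br bond is inert to peracid, and no stereocentre is formed.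

**Step 2**
Reactants: 2 (2-bromophenyl)-λ3-iodanediyl diacetate, 3 2,4-dibromophenol
Product: 5 1,5-dibromo-2-(2-bromophenoxy)-3-iodobenzene, via iodonium phenolate zwitterion 4 (not isolated)
Conditions: MeCN, 0 °C → rt, 2 h; 2,6-lutidine (2.2 equiv), rt, 1 h; then 80 °C, 4 h
Reagents that add atoms: none
Why: This is a known reaction type, aryliodonium phenolate formation followed by thermal I→O 1,4-aryl migration (a Smiles-type intramolecular ipso substitution at hypervalent iodine), in which the iodane attacks C6 (the only free ortho/para carbon of the electron-poor phenol, whose two bromines disfavour oxidative dearomatisation in the nucleophile-free medium) and the phenolate oxygen of 4 then takes the ortho-bromo-activated aryl group from iodine, so the ether bond forms and iodine stays on the carbon that must carry OH; no stereocentre is formed.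

**Step 3**
Reactants: 5 1,5-dibromo-2-(2-bromophenoxy)-3-iodobenzene
Product: 8 3,5-dibromo-2-(2-bromophenoxy)phenol, via arylmagnesium chloride 6 (not isolated), via dimethyl arylboronate 7 (not isolated)
Conditions: iPrMgCl (1.05 equiv), THF, −40 °C, 30 min; B(OMe)3 (1.5 equiv), −40 °C → rt; strip volatiles (removes iPrI); 30% H2O2, AcOH, THF, 0 °C → rt
Reagents that add atoms: hydrogen peroxide, OO (phenol oxygen of 8); isopropylmagnesium chloride, CC(C)[Mg]Cl (MgCl of 6 only); trimethyl borate, COB(OC)OC (B(OMe)2 of 7 only)
Why: Halogen–magnesium exchange is orders of magnitude faster at C–I than at C–Br, so only iodine is exchanged at −40 °C, Grignard 6 has no ortho halogen and cannot collapse to an aryne, and the borylation–oxidation sequence (1,2-aryl B→O shift) puts OH on the ipso carbon; no stereocentre is formed.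

**Step 4**
Reactants: 8 3,5-dibromo-2-(2-bromophenoxy)phenol
Product: 9 2,3,5-tribromo-6-(2-bromophenoxy)phenol (target)
Conditions: NBS (1.0 equiv, slow addition), iPr2NH (10 mol %), CH2Cl2, 0 °C → rt
Reagents that add atoms: N-bromosuccinimide, O=C1CCC(=O)N1Br
Why: This is an amine-mediated ortho-selective electrophilic bromination of a phenol, in which the N-bromoamine formed in situ hydrogen-bonds to the OH and delivers Br+ to the only free ortho carbon, while the para carbon is shielded by two flanking bromines and ring B is far less nucleophilic than the phenol ring; no stereocentre is formed.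

**Compound list**
1 | 1-bromo-2-iodobenzene | Brc1ccccc1I | starting material
2 | (2-bromophenyl)-λ3-iodanediyl diacetate | CC(=O)OI(OC(C)=O)c1ccccc1Br | intermediate
3 | 2,4-dibromophenol | Oc1ccc(Br)cc1Br | starting material
4 | 2,4-dibromo-6-[(2-bromophenyl)iodonio]phenolate | [O-]c1c(Br)cc(Br)cc1[I+]c1ccccc1Br | intermediate
5 | 1,5-dibromo-2-(2-bromophenoxy)-3-iodobenzene | Brc1cc(Br)c(Oc2ccccc2Br)c(I)c1 | intermediate
6 | [3,5-dibromo-2-(2-bromophenoxy)phenyl]magnesium chloride | Cl[Mg]c1cc(Br)cc(Br)c1Oc1ccccc1Br | intermediate
7 | dimethyl [3,5-dibromo-2-(2-bromophenoxy)phenyl]boronate | COB(OC)c1cc(Br)cc(Br)c1Oc1ccccc1Br | intermediate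
8 | 3,5-dibromo-2-(2-bromophenoxy)phenol | Oc1cc(Br)cc(Br)c1Oc1ccccc1Br | intermediate
9 | 2,3,5-tribromo-6-(2-bromophenoxy)phenol | Oc1c(Br)c(Br)cc(Br)c1Oc1ccccc1Br | target

Total step count: 4. Longest linear sequence: 4 (1 → 2 → 5 → 8 → 9).

**Three steps most likely to fail**

Step 2 is the highest risk. Phenol 3 carries only two bromines as acceptors, so the iodane may oxidise it to quinoid products instead of forming the C–I(III) bond. The fallback sets out from 3 and comes back to the route at 4. It takes the iodine from ring A, so no oxidant ever meets a free phenol.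
- Iodinate 3 at the free ortho carbon (NIS, cat. TsOH, MeCN) to give 2,4-dibromo-6-iodophenol F1.
- Cap the phenol (Ac2O, pyridine) to give 2,4-dibromo-6-iodophenyl acetate F2.
- Oxidise the iodine with mCPBA/BF3·OEt2 in CH2Cl2, then add bought 2-bromophenylboronic acid (OB(O)c1ccccc1Br). Regiospecific boron-to-iodine(III) exchange gives (2-acetoxy-3,5-dibromophenyl)(2-bromophenyl)iodonium tetrafluoroborate F3.
- K2CO3 in MeOH at 0 °C removes the acetate and releases zwitterion 4, which is heated as in step 2 to give 5.

Step 4 is the second risk. Bromination para to OH, or double bromination, would give isomers that are hard to separate. The fallback sets out from 2 and comes back at 9. It places the third bromine before the key step, so no late electrophilic substitution is needed.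
- Treat 2 with bought 2,4,5-tribromophenol (Oc1cc(Br)c(Br)cc1Br) under the step 2 conditions to give 3,4,6-tribromo-2-[(2-bromophenyl)iodonio]phenolate F4.
- Heating turns it into 1,2,5-tribromo-4-(2-bromophenoxy)-3-iodobenzene F5.
- iPrMgCl at −78 °C gives [2,3,5-tribromo-6-(2-bromophenoxy)phenyl]magnesium chloride F6. It is kept cold because it has an ortho bromine.
- B(OMe)3 gives dimethyl [2,3,5-tribromo-6-(2-bromophenoxy)phenyl]boronate F7, and H2O2/AcOH then gives 9 directly.

Step 3 is the third risk. Partial Br/Mg exchange on the electron-poor ring, or iodination of the product phenol during oxidation, could erode the yield. The fallback sets out from 5 and comes back at 8. It uses no organometallic and activates the iodine a second time as iodine(III).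
- Oxidise 5 with mCPBA/TsOH·H2O in MeCN at 77 °C and add 1,3,5-trimethoxybenzene to give [3,5-dibromo-2-(2-bromophenoxy)phenyl](2,4,6-trimethoxyphenyl)iodonium tosylate F8.
- Metal-free O-arylation of triisopropylsilanol (KOtBu, toluene) transfers the electron-poor, ortho-substituted aryl group. The trimethoxyphenyl group stays on iodine as the dummy ligand, and the product is [3,5-dibromo-2-(2-bromophenoxy)phenoxy]tri(propan-2-yl)silane F9.
- TBAF in THF then gives 8.

**Further compounds**
F1 | step 2 | 2,4-dibromo-6-iodophenol | Oc1c(Br)cc(Br)cc1I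
F2 | step 2 | 2,4-dibromo-6-iodophenyl acetate | CC(=O)Oc1c(Br)cc(Br)cc1I
F3 | step 2 | (2-acetoxy-3,5-dibromophenyl)(2-bromophenyl)iodonium tetrafluoroborate | CC(=O)Oc1c(Br)cc(Br)cc1[I+]c1ccccc1Br.F[B-](F)(F)F
F4 | step 4 | 3,4,6-tribromo-2-[(2-bromophenyl)iodonio]phenolate | [O-]c1c(Br)cc(Br)c(Br)c1[I+]c1ccccc1Br
F5 | step 4 | 1,2,5-tribromo-4-(2-bromophenoxy)-3-iodobenzene | Brc1cc(Br)c(Oc2ccccc2Br)c(I)c1Br
F6 | step 4 | [2,3,5-tribromo-6-(2-bromophenoxy)phenyl]magnesium chloride | Cl[Mg]c1c(Br)c(Br)cc(Br)c1Oc1ccccc1Br
F7 | step 4 | dimethyl [2,3,5-tribromo-6-(2-bromophenoxy)phenyl]boronate | COB(OC)c1c(Br)c(Br)cc(Br)c1Oc1ccccc1Br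
F8 | step 3 | [3,5-dibromo-2-(2-bromophenoxy)phenyl](2,4,6-trimethoxyphenyl)iodonium tosylate | COc1cc(OC)c([I+]c2cc(Br)cc(Br)c2Oc2ccccc2Br)c(OC)c1.Cc1ccc(S(=O)(=O)[O-])cc1
F9 | step 3 | [3,5-dibromo-2-(2-bromophenoxy)phenoxy]tri(propan-2-yl)silane | CC(C)[Si](Oc1cc(Br)cc(Br)c1Oc1ccccc1Br)(C(C)C)C(C)C
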